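A direct plan would join a ring A phenol to a ring B 4-bromobenzoate by an Ullmann coupling (ester A1),
exchange the ester carbon for oxygen (phenol A2), and then build ring C on that oxygen from a malonate and an
acetonedicarboxylate (triester A3, closed to isophthalate A4), ending with hydrogenolysis and decarboxylation.
Its weakest steps would be:
(a) the change of the ester of A1 into the hydroxyl of A2, which would take three operations (reduction, oxidation, Baeyer–Villiger) and add no complexity;
(b) the crossed Claisen C-acylation that would give A3, where O-acylation, ketene formation and double acylation would compete on the most advanced material;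
(c) the base-induced closure of A3 to A4, where the choice between carbocycle and 2-pyranone would be left to chance, with a double decarboxylation of a free heptaphenol still to follow.

**Plan of the new route**
Ring B carries O, O, H, O, H, O on C1 to C6 (C1 bears the ring A oxygen, C4 the ring C oxygen): three head-to-tail two-carbon units, each with one oxygenated carbon.
C2–C1 is therefore an aryloxyketene (ring A–O on the α-carbon), C6–C5 an alkoxyacetylene and C4–C3 an aryloxyacetylene (ring C–O on the alkyne); this pattern is what makes a ketene/ynol ether benzannulation possible.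
The retrosynthesis cuts ring B at C2–C3 and C4–C5 (key step) and at C1–C6 (ketene–ynol ether cycloaddition); both ether oxygens reach ring B as O–CH2 and O–C≡C bonds made on phenols.
Rings A and C enter as bought arenes; ring B arises last, from a cyclobutenone and an ynol ether, in one pericyclic cascade.
No carbon is exchanged for oxygen, no enolate acylation or Dieckmann closure occurs, nothing is decarboxylated, and the last step is a neutral hydrogenolysis.

Key step: step 9

Remark on the chemistry: 3,5-bis(benzyloxy)phenol, 1,3,5-tris(benzyloxy)benzene and benzyl alcohol are taken as commercial; the stereocentres of the cyclobutenone and of the transient intermediates are racemic and vanish on aromatisation; the target is achiral.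

**Step 1**
Reactants: 1 3,5-bis(benzyloxy)phenol
Product: 2 [3,5-bis(benzyloxy)phenoxy]acetic acid
Conditions: NaH (2.4 equiv), BrCH2CO2H (1.2 equiv), THF, 0 °C to 60 °C; then 1 M HCl
Reagents that add atoms: bromoacetic acid, OC(=O)CBr
Why: Williamson etherification (SN2) of the sodium phenoxide with sodium bromoacetate should give the aryloxyacetic acid, which already holds the ring A–O–C1 bond and the carbons C1 and C2 of ring B, and no stereocentre is formed.

**Step 2**
Reactants: 3 benzyl alcohol
Product: 4 benzyl (E)-1,2-dichloroethenyl ether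
Conditions: KH (1.1 equiv), THF, 0 °C; Cl2C=CHCl (1.1 equiv), 0 °C to rt
Reagents that add atoms: trichloroethylene, ClC=C(Cl)Cl
Why: Base-induced loss of HCl from trichloroethylene gives dichloroacetylene, to which the alkoxide adds anti (nucleophilic addition to a haloalkyne), so the E-dichloroenol ether should form as in the standard alkoxyacetylene synthesis.

**Step 3**
Reactants: 4 benzyl (E)-1,2-dichloroethenyl ether
Product: 7 benzyl ethynyl ether, via chloroalkyne 5 (not isolated), via lithium acetylide 6 (not isolated)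
Conditions: n-BuLi (2.3 equiv), Et2O, −78 °C to −40 °C; MeOH, −78 °C; cold aqueous wash, solution in Et2O–pentane kept at −20 °C and used at once
Reagents that add atoms: none
Why: Dehydrochlorination to chloroalkyne 5 and chlorine–lithium exchange give acetylide 6 (the standard elimination route to ynol ethers), whose protonation at low temperature frees the ynol ether, which is kept cold because benzyl alkynyl ethers undergo a [3,3] sigmatropic shift on warming.

**Step 4**
Reactants: 2 [3,5-bis(benzyloxy)phenoxy]acetic acid; 7 benzyl ethynyl ether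
Product: 10 3-(benzyloxy)-4-[3,5-bis(benzyloxy)phenoxy]cyclobut-2-en-1-one (racemic), via acid chloride 8 (not isolated), via aryloxyketene 9 (not isolated)
Conditions: 2, 1-chloro-N,N,2-trimethylprop-1-en-1-amine (1.1 equiv), CH2Cl2, 0 °C, 1 h; then added over 4 h to 7 (1.5 equiv), Et3N (1.3 equiv), CH2Cl2, 0 °C to rt
Reagents that add atoms: none
Why: The neutral α-chloroenamine should form chloride 8 without attacking the electron-rich ring, triethylamine then generates aryloxyketene 9, and its [2+2] cycloaddition with the ynol ether (ketene–alkoxyalkyne cycloaddition) joins the ketene carbonyl carbon to the nucleophilic CH terminus and so gives the 3-alkoxy-4-aryloxycyclobutenone, whose C4 centre is racemic and is erased on aromatisation.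

**Step 5**
Reactants: 11 1,3,5-tris(benzyloxy)benzene
Product: 12 2-bromo-1,3,5-tris(benzyloxy)benzene
Conditions: NBS (1.0 equiv), CH2Cl2, −78 °C to 0 °C, dark
Reagents that add atoms: N-bromosuccinimide, O=C1CCC(=O)N1Br
Why: Electrophilic aromatic bromination of the phloroglucinol triether, whose three free ring positions are equivalent, should stop at the monobromide with one equivalent of reagent at low temperature.

**Step 6**
Reactants: 12 2-bromo-1,3,5-tris(benzyloxy)benzene
Product: 15 2,4,6-tris(benzyloxy)phenol, via aryllithium 13 (not isolated), via arylboronate 14 (not isolated)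
Conditions: n-BuLi (1.1 equiv), THF, −78 °C; B(OMe)3 (1.5 equiv), −78 °C to 0 °C; AcOH (1.2 equiv), 30% H2O2 (2 equiv), 0 °C to rt
Reagents that add atoms: hydrogen peroxide, OO
Why: Bromine–lithium exchange (faster than benzylic metalation at −78 °C), borylation and oxidative 1,2-migration of the aryl group from boron to oxygen (boronate oxidation) should install the hindered oxygen of ring C.

**Step 7**
Reactants: 15 2,4,6-tris(benzyloxy)phenol
Product: 16 1,3,5-tris(benzyloxy)-2-{[(E)-1,2-dichloroethenyl]oxy}benzene
Conditions: Cl2C=CHCl (1.5 equiv), K2CO3 (2 equiv), DMF, 70 °C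
Reagents that add atoms: trichloroethylene, ClC=C(Cl)Cl
Why: As in step 2, the phenoxide adds anti to dichloroacetylene formed in the flask (nucleophilic addition to a haloalkyne), a small linear electrophile that the 2,6-disubstituted phenoxide should reach without difficulty, so the future ring C–O–C4 bond is made without any aryl–oxygen coupling.

**Step 8**
Reactants: 16 1,3,5-tris(benzyloxy)-2-{[(E)-1,2-dichloroethenyl]oxy}benzene
Product: 19 1,3,5-tris(benzyloxy)-2-(ethynyloxy)benzene, via chloroalkyne 17 (not isolated), via lithium acetylide 18 (not isolated)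
Conditions: n-BuLi (2.3 equiv), THF, −78 °C to −40 °C; MeOH, −78 °C; aqueous work-up below 0 °C, stored cold in solution
Reagents that add atoms: none
Why: Dehydrochlorination to chloroalkyne 17, chlorine–lithium exchange to acetylide 18 and protonation (the standard route to aryl ynol ethers) should give the terminal aryloxyacetylene, the vinylic deprotonation being much faster than attack of butyllithium on the benzyl ethers.

**Step 9 (key step)**
Reactants: 10 3-(benzyloxy)-4-[3,5-bis(benzyloxy)phenoxy]cyclobut-2-en-1-one; 19 1,3,5-tris(benzyloxy)-2-(ethynyloxy)benzene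
Product: 24 3-(benzyloxy)-2-[3,5-bis(benzyloxy)phenoxy]-5-[2,4,6-tris(benzyloxy)phenoxy]phenol, via vinylketene 20 (not isolated), via vinylcyclobutenone 21 (not isolated), via dienylketene 22 (not isolated), via cyclohexadienone 23 (not isolated)
Conditions: 10 (1.0 equiv), 19 (1.4 equiv), degassed toluene (0.2 M), 90 °C, Ar; then K2CO3 (0.2 equiv), MeOH–THF, rt; 0.5 M HCl wash
Reagents that add atoms: none
Why: Proposed new method: heating should open cyclobutenone 10 by a 4π electrocyclic reaction (the C4 aryloxy donor rotating outward) to vinylketene 20, whose ketene carbon is attacked by the nucleophilic CH terminus of ynol ether 19 in a [2+2] cycloaddition to 21; reversible 4π opening of 21 to dienylketene 22, 6π electrocyclisation to cyclohexadienone 23 and enolisation then give phenol 24. The closest known reaction type is the Danheiser benzannulation of cyclobutenones with alkoxy- and silyloxyacetylenes; what lacks precedent is an aryl ethynyl ether as the ketenophile together with a 4-aryloxy-3-alkoxycyclobutenone, which should react in the same sense because an aryloxy group still polarises the alkyne towards its CH terminus and an oxygen donor at C4 eases ring opening. Ring B is closed by a six-electron electrocyclisation between the ketene carbon (C2) and C1 after the cycloaddition has made C2–C3 and C4–C5, so closure on oxygen is not open to the mechanism. No stereocentre survives: the racemic centres of 10, 21 and 23 and the alkene geometries of 20 to 22 are lost on aromatisation. The selectivity needed is regiochemical (the two aryloxy groups para, the free hydroxyl next to the ring A oxygen); it is secured by the polarity of the ynol ether, whose oxygenated carbon bonds to the ketene α-carbon (C5), and by the fixed places of the substituents in 10. The excess of 19 and the closing methanolysis answer the known side reaction in which the product phenol is acylated by 20.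

**Step 10**
Reactants: 24 3-(benzyloxy)-2-[3,5-bis(benzyloxy)phenoxy]-5-[2,4,6-tris(benzyloxy)phenoxy]phenol
Product: 25 triphlorethol A, 2-[4-(3,5-dihydroxyphenoxy)-3,5-dihydroxyphenoxy]benzene-1,3,5-triol
Conditions: H2 (1 atm), 10% Pd/C, degassed THF–MeOH 1:1, rt; filtration under Ar, concentration, freeze-drying from degassed water
Reagents that add atoms: none
Why: Catalytic hydrogenolysis of the six benzyl aryl ethers over palladium under neutral conditions should leave both diaryl ether bonds intact and release the achiral heptaphenol with toluene as the only by-product.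

**Compound list**
1 | 3,5-bis(benzyloxy)phenol | Oc1cc(OCc2ccccc2)cc(OCc2ccccc2)c1 | starting material
2 | [3,5-bis(benzyloxy)phenoxy]acetic acid | OC(=O)COc1cc(OCc2ccccc2)cc(OCc2ccccc2)c1 | intermediate
3 | benzyl alcohol | OCc1ccccc1 | starting material
4 | benzyl (E)-1,2-dichloroethenyl ether | Cl/C=C(/Cl)OCc1ccccc1 | intermediate
5 | benzyl chloroethynyl ether (chloroalkyne) | ClC#COCc1ccccc1 | intermediate
6 | lithium (benzyloxy)ethynide (lithium acetylide) | [Li]C#COCc1ccccc1 | intermediate
7 | benzyl ethynyl ether | C#COCc1ccccc1 | intermediate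
8 | [3,5-bis(benzyloxy)phenoxy]acetyl chloride (acid chloride) | ClC(=O)COc1cc(OCc2ccccc2)cc(OCc2ccccc2)c1 | intermediate
9 | 2-[3,5-bis(benzyloxy)phenoxy]ethen-1-one (aryloxyketene) | O=C=COc1cc(OCc2ccccc2)cc(OCc2ccccc2)c1 | intermediate
10 | 3-(benzyloxy)-4-[3,5-bis(benzyloxy)phenoxy]cyclobut-2-en-1-one (racemic) | O=C1C=C(OCc2ccccc2)C1Oc1cc(OCc2ccccc2)cc(OCc2ccccc2)c1 | intermediate
11 | 1,3,5-tris(benzyloxy)benzene | c1c(OCc2ccccc2)cc(OCc2ccccc2)cc1OCc1ccccc1 | starting material
12 | 2-bromo-1,3,5-tris(benzyloxy)benzene | Brc1c(OCc2ccccc2)cc(OCc2ccccc2)cc1OCc1ccccc1 | intermediate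
13 | [2,4,6-tris(benzyloxy)phenyl]lithium (aryllithium) | [Li]c1c(OCc2ccccc2)cc(OCc2ccccc2)cc1OCc1ccccc1 | intermediate
14 | dimethyl [2,4,6-tris(benzyloxy)phenyl]boronate (arylboronate) | COB(OC)c1c(OCc2ccccc2)cc(OCc2ccccc2)cc1OCc1ccccc1 | intermediate
15 | 2,4,6-tris(benzyloxy)phenol | Oc1c(OCc2ccccc2)cc(OCc2ccccc2)cc1OCc1ccccc1 | intermediate
16 | 1,3,5-tris(benzyloxy)-2-{[(E)-1,2-dichloroethenyl]oxy}benzene | Cl/C=C(/Cl)Oc1c(OCc2ccccc2)cc(OCc2ccccc2)cc1OCc1ccccc1 | intermediate
17 | 1,3,5-tris(benzyloxy)-2-[(chloroethynyl)oxy]benzene (chloroalkyne) | ClC#COc1c(OCc2ccccc2)cc(OCc2ccccc2)cc1OCc1ccccc1 | intermediate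
18 | lithium [2,4,6-tris(benzyloxy)phenoxy]ethynide (lithium acetylide) | [Li]C#COc1c(OCc2ccccc2)cc(OCc2ccccc2)cc1OCc1ccccc1 | intermediate
19 | 1,3,5-tris(benzyloxy)-2-(ethynyloxy)benzene | C#COc1c(OCc2ccccc2)cc(OCc2ccccc2)cc1OCc1ccccc1 | intermediate
20 | (3Z)-3-(benzyloxy)-4-[3,5-bis(benzyloxy)phenoxy]buta-1,3-dien-1-one (vinylketene) | O=C=C/C(OCc1ccccc1)=C/Oc1cc(OCc2ccccc2)cc(OCc2ccccc2)c1 | intermediate
21 | 4-{(Z)-1-(benzyloxy)-2-[3,5-bis(benzyloxy)phenoxy]ethenyl}-3-[2,4,6-tris(benzyloxy)phenoxy]cyclobut-2-en-1-one (vinylcyclobutenone, racemic) | O=C1C=C(Oc2c(OCc3ccccc3)cc(OCc3ccccc3)cc2OCc2ccccc2)C1/C(OCc1ccccc1)=C/Oc1cc(OCc2ccccc2)cc(OCc2ccccc2)c1 | intermediate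
22 | (3E,5Z)-5-(benzyloxy)-6-[3,5-bis(benzyloxy)phenoxy]-3-[2,4,6-tris(benzyloxy)phenoxy]hexa-1,3,5-trien-1-one (dienylketene, the isomer that cyclises) | O=C=C/C(Oc1c(OCc2ccccc2)cc(OCc2ccccc2)cc1OCc1ccccc1)=C\C(OCc1ccccc1)=C\Oc1cc(OCc2ccccc2)cc(OCc2ccccc2)c1 | intermediate
23 | 5-(benzyloxy)-6-[3,5-bis(benzyloxy)phenoxy]-3-[2,4,6-tris(benzyloxy)phenoxy]cyclohexa-2,4-dien-1-one (cyclohexadienone, racemic) | O=C1C=C(Oc2c(OCc3ccccc3)cc(OCc3ccccc3)cc2OCc2ccccc2)C=C(OCc2ccccc2)C1Oc1cc(OCc2ccccc2)cc(OCc2ccccc2)c1 | intermediate
24 | 3-(benzyloxy)-2-[3,5-bis(benzyloxy)phenoxy]-5-[2,4,6-tris(benzyloxy)phenoxy]phenol | Oc1cc(Oc2c(OCc3ccccc3)cc(OCc3ccccc3)cc2OCc2ccccc2)cc(OCc2ccccc2)c1Oc1cc(OCc2ccccc2)cc(OCc2ccccc2)c1 | intermediate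
25 | triphlorethol A, 2-[4-(3,5-dihydroxyphenoxy)-3,5-dihydroxyphenoxy]benzene-1,3,5-triol (achiral) | Oc1cc(O)cc(Oc2c(O)cc(Oc3c(O)cc(O)cc3O)cc2O)c1 | target

**Count and risks**
Total step count: 10. Longest linear sequence: 6 steps (steps 5, 6, 7, 8, 9, 10, from 1,3,5-tris(benzyloxy)benzene).

Steps most likely to fail:

Step 9 (bears the label). The aryl ynol ether may be too weak a ketenophile, so that the vinylketene recloses or dimerises, the product phenol is acylated, or the ynol ether oligomerises at the temperature that ring opening needs. The fallback uses known copper-mediated diaryl ether couplings, sets out from phenol 15 and returns at 25. Commercial 4-bromo-2,6-dimethoxyphenol would be O-arylated with commercial 3,5-bis(benzyloxy)phenylboronic acid under Chan–Lam conditions (Cu(OAc)2, pyridine, 4 Å sieves, CH2Cl2, air) to 5-bromo-2-[3,5-bis(benzyloxy)phenoxy]-1,3-dimethoxybenzene F1. Ullmann coupling of F1 with the hindered phenol 15 (CuI, picolinic acid, K3PO4, DMSO, 100 °C) would give 1,3,5-tris(benzyloxy)-2-{4-[3,5-bis(benzyloxy)phenoxy]-3,5-dimethoxyphenoxy}benzene F2. Hydrogenolysis (H2, Pd/C) would give 2-[4-(3,5-dihydroxyphenoxy)-3,5-dimethoxyphenoxy]benzene-1,3,5-triol F3, and BBr3 in CH2Cl2 (−78 °C to rt) would cleave the two methyl ethers to 25.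

Step 4. The benzyl ynol ether may be lost by sigmatropic rearrangement or hydration before the ketene is trapped, and the aryloxyketene may dimerise faster than it cycloadds. The fallback sets out from acid 2 and returns at 10. The ketene would be generated in the same way in the presence of commercial, thermally robust ethoxyacetylene to give 4-[3,5-bis(benzyloxy)phenoxy]-3-ethoxycyclobut-2-en-1-one F4. Acid-catalysed exchange of the vinylogous ester with benzyl alcohol (pyridinium p-toluenesulfonate, toluene, 4 Å sieves, ethanol removed) would then give 10. The exchange cannot scramble the regiochemistry, because the carbonyl and alkoxy carbons both flank the aryloxy carbon. Steps 2 and 3 would then not be needed.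

Step 10. Hydrogenolysis of six benzyl ethers may stall through adsorption of the polyphenol on the catalyst, and the free heptaphenol may oxidise in air during filtration and concentration. The fallback sets out from 24 and returns at 25. The crude hydrogenolysis mixture would be acetylated at once (Ac2O, pyridine) to triphlorethol A heptaacetate F5, which is robust and can be purified on silica. Acid-catalysed methanolysis (acetyl chloride, catalytic, in degassed MeOH, rt, Ar) would then release 25 with only volatile by-products.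

**Further compounds**
F1 | step 9 | 5-bromo-2-[3,5-bis(benzyloxy)phenoxy]-1,3-dimethoxybenzene | COc1cc(Br)cc(OC)c1Oc1cc(OCc2ccccc2)cc(OCc2ccccc2)c1
F2 | step 9 | 1,3,5-tris(benzyloxy)-2-{4-[3,5-bis(benzyloxy)phenoxy]-3,5-dimethoxyphenoxy}benzene | COc1cc(Oc2c(OCc3ccccc3)cc(OCc3ccccc3)cc2OCc2ccccc2)cc(OC)c1Oc1cc(OCc2ccccc2)cc(OCc2ccccc2)c1
F3 | step 9 | 2-[4-(3,5-dihydroxyphenoxy)-3,5-dimethoxyphenoxy]benzene-1,3,5-triol | COc1cc(Oc2c(O)cc(O)cc2O)cc(OC)c1Oc1cc(O)cc(O)c1
F4 | step 4 | 4-[3,5-bis(benzyloxy)phenoxy]-3-ethoxycyclobut-2-en-1-one (racemic) | CCOC1=CC(=O)C1Oc1cc(OCc2ccccc2)cc(OCc2ccccc2)c1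
F5 | step 10 | triphlorethol A heptaacetate, 2-{4-[3,5-bis(acetyloxy)phenoxy]-3,5-bis(acetyloxy)phenoxy}benzene-1,3,5-triyl triacetate | CC(=O)Oc1cc(OC(C)=O)cc(Oc2c(OC(C)=O)cc(Oc3c(OC(C)=O)cc(OC(C)=O)cc3OC(C)=O)cc2OC(C)=O)c1
A1 | direct plan | benzyl 3,5-bis(benzyloxy)-4-[3,5-bis(benzyloxy)phenoxy]benzoate | O=C(OCc1ccccc1)c1cc(OCc2ccccc2)c(Oc2cc(OCc3ccccc3)cc(OCc3ccccc3)c2)c(OCc2ccccc2)c1
A2 | direct plan | 3,5-bis(benzyloxy)-4-[3,5-bis(benzyloxy)phenoxy]phenol | Oc1cc(OCc2ccccc2)c(Oc2cc(OCc3ccccc3)cc(OCc3ccccc3)c2)c(OCc2ccccc2)c1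
A3 | direct plan | tribenzyl 1-{3,5-bis(benzyloxy)-4-[3,5-bis(benzyloxy)phenoxy]phenoxy}-2,4-dioxopentane-1,3,5-tricarboxylate | O=C(OCc1ccccc1)C(Oc1cc(OCc2ccccc2)c(Oc2cc(OCc3ccccc3)cc(OCc3ccccc3)c2)c(OCc2ccccc2)c1)C(=O)C(C(=O)OCc1ccccc1)C(=O)CC(=O)OCc1ccccc1
A4 | direct plan | dibenzyl 5-{3,5-bis(benzyloxy)-4-[3,5-bis(benzyloxy)phenoxy]phenoxy}-2,4,6-trihydroxybenzene-1,3-dicarboxylate | Oc1c(C(=O)OCc2ccccc2)c(O)c(C(=O)OCc2ccccc2)c(O)c1Oc1cc(OCc2ccccc2)c(Oc2cc(OCc3ccccc3)cc(OCc3ccccc3)c2)c(OCc2ccccc2)c1
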